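**Plan**
- Cuts, in retrosynthetic order: C2–C3 of ring C (carbene C–H insertion), the O1–CH2 ether bond to ring B (Mitsunobu), the C4a–acetyl bond (directed metalation and acylation), the C8–C1'' aryl–alkyl bond (Negishi coupling), and C2''–C3'' inside the lavandulyl unit (auxiliary-controlled alkylation).
- Forward: the lavandulyl iodide is made by deconjugative Evans alkylation and coupled to the carbon between the two MOM-protected oxygens of 5-methoxyresorcinol. The acetyl group is added, the future O1 is benzylated with the ring B alcohol, and the acetyl group is turned into a diazoketone. Ring C is the only ring made and closes last; desilylation ends the route.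
- Enabling feature: in the open precursor C2 is the O1-bound benzylic CH2 of the 2,4-dioxygenated ring B, 1,6 to the carbene carbon C3 through C4, C4a, C8a and O1. The 1,5 atom is O1 itself, so only the six-membered pyranone can form, and both carbons react with reversed polarity (electrophilic C3, hydridic C2–H).
- Helpers and their removal: the diazo group leaves as N2, the MOM groups direct both lithiations and are then cleaved, the TIPS ethers come off last, and the oxazolidinone is returned.
- Stereochemistry: C2'' comes from (S)-4-benzyloxazolidin-2-one (alkylation anti to the benzyl group). C2 comes from the chiral dirhodium prolinate catalyst, which picks one of the two diastereotopic benzylic hydrogens.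

Key step: step 15

Assumption: the sense of induction of the prolinate catalyst on this substrate cannot be predicted with certainty. The ligand enantiomer giving 2S is chosen by trial.

In the names below, (R)-lavandulyl = (2R)-5-methyl-2-(prop-1-en-2-yl)hex-4-en-1-yl and TIPS = triisopropylsilyl.

**Step 1**
Reactants: 1 (S)-4-benzyloxazolidin-2-one; 2 3-methylbut-2-enoyl chloride
Product: 4 (S)-4-benzyl-3-(3-methylbut-2-enoyl)oxazolidin-2-one, via N-lithio oxazolidinone 3 (not isolated)
Conditions: n-BuLi, THF, −78 °C; then 2, −78 → 0 °C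
Reagents that add atoms: n-BuLi, [Li]CCCC (its lithium is held only in intermediate 3; nothing from reagents stays in 4)
Why: N-acylation of the lithiated oxazolidinone with the acid chloride is the standard entry to N-enoyl imides and avoids the vinylketene pathway that amine bases would open.

**Step 2**
Reactants: 4; 5 1-bromo-3-methylbut-2-ene (prenyl bromide)
Product: 7 (S)-4-benzyl-3-[(2S)-5-methyl-2-(prop-1-en-2-yl)hex-4-enoyl]oxazolidin-2-one, via sodium (Z)-dienolate 6 (not isolated)
Conditions: NaN(SiMe3)2, THF, −78 °C; then 5, −78 → −40 °C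
Reagents that add atoms: NaN(SiMe3)2, [Na]N([Si](C)(C)C)[Si](C)(C)C (its sodium is held only in intermediate 6; nothing from reagents stays in 7)
Why: γ-deprotonation of the s-cis enoyl imide should give the chelated (Z)-dienolate, which is alkylated at the α-carbon on the face away from the benzyl group (deconjugative Evans alkylation), setting the future C2'' center.

**Step 3**
Reactants: 7
Product: 8 (S)-lavandulol, (2S)-5-methyl-2-(prop-1-en-2-yl)hex-4-en-1-ol
Conditions: LiBH4, H2O (1 equiv), Et2O, 0 °C
Reagents that add atoms: none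
Why: reductive cleavage of the imide at the exocyclic carbonyl with LiBH4 should give the primary alcohol and return the auxiliary without touching the alkenes or the allylic stereocenter.

**Step 4**
Reactants: 8
Product: 9 (S)-lavandulyl iodide, (3S)-3-(iodomethyl)-2,6-dimethylhepta-1,5-diene
Conditions: I2, PPh3, imidazole, CH2Cl2, 0 °C → rt
Reagents that add atoms: iodine, II
Why: Appel-type iodination replaces the primary hydroxyl by SN2 at CH2, so the neighbouring stereocenter is not involved.

**Step 5**
Reactants: 10 5-methoxyresorcinol (5-methoxybenzene-1,3-diol)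
Product: 11 1-methoxy-3,5-bis(methoxymethoxy)benzene
Conditions: MOMCl, i-Pr2NEt, CH2Cl2, 0 °C → rt
Reagents that add atoms: chloromethyl methyl ether, COCCl
Why: double O-alkylation of the phenols (Williamson-type) installs the two acetal groups that later direct both lithiations.

**Step 6**
Reactants: 11
Product: 13 2-iodo-5-methoxy-1,3-bis(methoxymethoxy)benzene, via aryllithium 12 (not isolated)
Conditions: n-BuLi, THF, 0 °C; then I2, −78 °C → rt
Reagents that add atoms: n-BuLi, [Li]CCCC (its lithium is held only in intermediate 12); iodine, II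
Why: directed ortho-metalation should occur at the carbon between the two chelating OMOM groups in preference to the OMOM/OMe-flanked positions, and iodine traps the aryllithium.

**Step 7**
Reactants: 9; 13
Product: 15 5-methoxy-1,3-bis(methoxymethoxy)-2-[(R)-lavandulyl]benzene, via (S)-lavandulylzinc iodide 14 (not isolated)
Conditions: Zn dust (activated with BrCH2CH2Br and Me3SiCl), DMA, 40 °C; then 13, Pd(OAc)2 (3 mol %), SPhos (6 mol %), THF/DMA, 50 °C
Reagents that add atoms: zinc, [Zn] (held only in intermediate 14; nothing from reagents stays in 15)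
Why: Negishi coupling of a primary alkylzinc iodide with the aryl iodide, in which the bulky biarylphosphine on zerovalent palladium speeds reductive elimination at the doubly ortho-substituted aryl and suppresses β-hydride elimination; the stereocenter is β to zinc and takes no part.

**Step 8**
Reactants: 15
Product: 17 1-{6-methoxy-2,4-bis(methoxymethoxy)-3-[(R)-lavandulyl]phenyl}ethan-1-one, via aryllithium 16 (not isolated)
Conditions: n-BuLi, TMEDA, THF, −20 → 0 °C; then MeC(O)N(OMe)Me, −78 °C → rt; aq. NH4Cl
Reagents that add atoms: n-BuLi, [Li]CCCC (its lithium is held only in intermediate 16); N-methoxy-N-methylacetamide, CC(=O)N(C)OC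
Why: a second directed ortho-metalation at one of the two constitutionally equivalent OMOM/OMe-flanked positions followed by Weinreb amide acylation stops cleanly at the methyl ketone.

**Step 9**
Reactants: 17
Product: 18 1-{2,4-dihydroxy-6-methoxy-3-[(R)-lavandulyl]phenyl}ethan-1-one
Conditions: HCl (cat., 1.25 M in MeOH), MeOH, 0 °C → rt
Reagents that add atoms: none
Why: acid-catalysed transacetalisation of aryl MOM ethers to methanol should be much faster than protonation of the side-chain alkenes at this acidity and temperature, so both phenols are freed without chroman formation.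

**Step 10**
Reactants: 18
Product: 19 1-{2-hydroxy-6-methoxy-3-[(R)-lavandulyl]-4-(triisopropylsilyloxy)phenyl}ethan-1-one
Conditions: TIPSCl (1.05 equiv), imidazole, DMF, 0 °C → rt
Reagents that add atoms: triisopropylsilyl chloride, CC(C)[Si](Cl)(C(C)C)C(C)C
Why: chemoselective silylation, since the 4-hydroxyl is free while the 2-hydroxyl is hydrogen-bonded to the acetyl carbonyl and far less nucleophilic.

**Step 11**
Reactants: 20 2-hydroxy-4-methoxybenzaldehyde
Product: 21 4-methoxy-2-(triisopropylsilyloxy)benzaldehyde
Conditions: TIPSCl, imidazole, DMF, rt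
Reagents that add atoms: triisopropylsilyl chloride, CC(C)[Si](Cl)(C(C)C)C(C)C
Why: standard silylation of a phenol, giving an ether that withstands the later base and carbene steps and is cleaved by fluoride.

**Step 12**
Reactants: 21
Product: 22 [4-methoxy-2-(triisopropylsilyloxy)phenyl]methanol
Conditions: NaBH4, MeOH/THF, 0 °C
Reagents that add atoms: none
Why: borohydride reduction of the aldehyde, with the bulky TIPS group resisting migration from the phenolic to the benzylic oxygen.

**Step 13**
Reactants: 19; 22
Product: 23 1-{6-methoxy-2-{[4-methoxy-2-(triisopropylsilyloxy)phenyl]methoxy}-3-[(R)-lavandulyl]-4-(triisopropylsilyloxy)phenyl}ethan-1-one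
Conditions: PPh3, DIAD, THF, 0 °C → rt
Reagents that add atoms: none
Why: Mitsunobu etherification alkylates the acidic ortho-acyl phenol at oxygen with the activated primary benzylic alcohol under neutral conditions that spare both aryl silyl ethers.

**Step 14**
Reactants: 23
Product: 26 2-diazo-1-{6-methoxy-2-{[4-methoxy-2-(triisopropylsilyloxy)phenyl]methoxy}-3-[(R)-lavandulyl]-4-(triisopropylsilyloxy)phenyl}ethan-1-one, via lithium enolate 24 (not isolated), via trifluoroacetyl ketone 25 (not isolated)
Conditions: LiN(SiMe3)2, THF, −78 °C; CF3CO2CH2CF3, −78 °C; dilute aq. HCl wash; then MsN3, Et3N, H2O (1 equiv), MeCN, rt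
Reagents that add atoms: LiN(SiMe3)2, [Li]N([Si](C)(C)C)[Si](C)(C)C (lithium held only in 24); 2,2,2-trifluoroethyl trifluoroacetate, O=C(OCC(F)(F)F)C(F)(F)F (trifluoroacetyl held only in 25); methanesulfonyl azide, CS(=O)(=O)N=[N+]=[N-] (the two diazo nitrogens of 26)
Why: detrifluoroacetylative diazo transfer, in which the kinetic enolate of the methyl ketone is trifluoroacetylated and the activated 1,3-dicarbonyl undergoes Regitz diazo transfer with loss of the trifluoroacetyl group.

**Step 15**
Reactants: 26
Product: 27 (2S)-5-methoxy-2-[4-methoxy-2-(triisopropylsilyloxy)phenyl]-8-[(R)-lavandulyl]-7-(triisopropylsilyloxy)-2,3-dihydro-4H-chromen-4-one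
Conditions: Rh2(BSP)4 [dirhodium tetrakis(1-(phenylsulfonyl)pyrrolidine-2-carboxylate), divalent rhodium] (1–2 mol %) of the handedness that delivers the 2S configuration, CH2Cl2, 0 °C → rt, slow addition of 26
Reagents that add atoms: none
Why: The dirhodium carboxylate decomposes the diazoketone with loss of N2 to a transient, catalyst-bound electrophilic carbene at C3, which inserts into one of the two benzylic C–H bonds of the O1–CH2–aryl group through a concerted, asynchronous three-centre transition state (hydride-like transfer from C2 as the C2–C3 bond forms), so two carbons are joined with both natural polarities reversed. The closest known reaction type is the intramolecular C–H insertion of 2-alkoxyaryl diazomethyl ketones to chroman-4-ones under chiral dirhodium carboxylate catalysis. Ring C closes as a six-membered ring by 1,6-insertion, with the carbene carbon and the C–H carbon both becoming ring members; no five-membered alternative exists because the 1,5 atom is O1. The new stereocenter C2 is set under catalyst control, the chiral prolinate ligands distinguishing the two diastereotopic benzylic hydrogens in the transition state, while the distant C2'' center should have no say. The step needs chemoselectivity for this C–H bond over ylide formation at O1 with a following [1,2]-benzyl (Stevens) shift, over insertion into the C5 methoxy C–H, over attack on ring B and over cyclopropanation of the side-chain alkenes. The substrate secures this because the C2–H bond is secondary and doubly activated by O1 and by the ortho- and para-oxygenated ring B, the methoxy C–H is primary, O1 is a weakly basic, doubly ortho-flanked aryl ether oxygen conjugated to the acyl-bearing ring A, and the alkenes could only be reached through strained eight- to ten-membered meta-bridged rings, while slow addition keeps intermolecular pathways down.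

**Step 16**
Reactants: 27
Product: 28 (2S)-7-hydroxy-2-(2-hydroxy-4-methoxyphenyl)-5-methoxy-8-[(R)-lavandulyl]-2,3-dihydro-4H-chromen-4-one (target)
Conditions: Bu4NF, AcOH (1:1.2), THF, 0 °C
Reagents that add atoms: none
Why: fluoride-mediated cleavage of both aryl silyl ethers, buffered with acetic acid so that neither base-induced ring opening at C2–O1 (retro-oxa-Michael, which would scramble C2) nor acid-induced addition of the phenols to the side-chain alkenes should occur.

**Compound list**
1 | (S)-4-benzyloxazolidin-2-one | O=C1N[C@@H](Cc2ccccc2)CO1 | starting material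
2 | 3-methylbut-2-enoyl chloride | CC(C)=CC(=O)Cl | starting material
3 | N-lithio (S)-4-benzyloxazolidin-2-one | [Li+].O=C1[N-][C@@H](Cc2ccccc2)CO1 | intermediate (not isolated)
4 | (S)-4-benzyl-3-(3-methylbut-2-enoyl)oxazolidin-2-one | CC(C)=CC(=O)N1[C@@H](Cc2ccccc2)COC1=O | intermediate
5 | 1-bromo-3-methylbut-2-ene | CC(C)=CCBr | starting material
6 | sodium (Z)-dienolate of 4 | C=C(C)/C=C(\[O-])N1[C@@H](Cc2ccccc2)COC1=O.[Na+] | intermediate (not isolated)
7 | (S)-4-benzyl-3-[(2S)-5-methyl-2-(prop-1-en-2-yl)hex-4-enoyl]oxazolidin-2-one | CC(C)=CC[C@@H](C(C)=C)C(=O)N1[C@@H](Cc2ccccc2)COC1=O | intermediate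
8 | (S)-lavandulol | C=C(C)[C@H](CC=C(C)C)CO | intermediate
9 | (S)-lavandulyl iodide | C=C(C)[C@H](CC=C(C)C)CI | intermediate
10 | 5-methoxyresorcinol | COc1cc(O)cc(O)c1 | starting material
11 | 1-methoxy-3,5-bis(methoxymethoxy)benzene | COCOc1cc(OC)cc(OCOC)c1 | intermediate
12 | [4-methoxy-2,6-bis(methoxymethoxy)phenyl]lithium | COCOc1cc(OC)cc(OCOC)c1[Li] | intermediate (not isolated)
13 | 2-iodo-5-methoxy-1,3-bis(methoxymethoxy)benzene | COCOc1cc(OC)cc(OCOC)c1I | intermediate
14 | (S)-lavandulylzinc iodide | C=C(C)[C@H](CC=C(C)C)C[Zn]I | intermediate (not isolated)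
15 | 5-methoxy-1,3-bis(methoxymethoxy)-2-[(R)-lavandulyl]benzene | C=C(C)[C@H](CC=C(C)C)Cc1c(OCOC)cc(OC)cc1OCOC | intermediate
16 | {2-methoxy-4,6-bis(methoxymethoxy)-5-[(R)-lavandulyl]phenyl}lithium | C=C(C)[C@H](CC=C(C)C)Cc1c(OCOC)cc(OC)c([Li])c1OCOC | intermediate (not isolated)
17 | 1-{6-methoxy-2,4-bis(methoxymethoxy)-3-[(R)-lavandulyl]phenyl}ethan-1-one | C=C(C)[C@H](CC=C(C)C)Cc1c(OCOC)cc(OC)c(C(C)=O)c1OCOC | intermediate
18 | 1-{2,4-dihydroxy-6-methoxy-3-[(R)-lavandulyl]phenyl}ethan-1-one | C=C(C)[C@H](CC=C(C)C)Cc1c(O)cc(OC)c(C(C)=O)c1O | intermediate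
19 | 1-{2-hydroxy-6-methoxy-3-[(R)-lavandulyl]-4-(triisopropylsilyloxy)phenyl}ethan-1-one | C=C(C)[C@H](CC=C(C)C)Cc1c(O[Si](C(C)C)(C(C)C)C(C)C)cc(OC)c(C(C)=O)c1O | intermediate
20 | 2-hydroxy-4-methoxybenzaldehyde | COc1ccc(C=O)c(O)c1 | starting material
21 | 4-methoxy-2-(triisopropylsilyloxy)benzaldehyde | COc1ccc(C=O)c(O[Si](C(C)C)(C(C)C)C(C)C)c1 | intermediate
22 | [4-methoxy-2-(triisopropylsilyloxy)phenyl]methanol | COc1ccc(CO)c(O[Si](C(C)C)(C(C)C)C(C)C)c1 | intermediate
23 | 1-{6-methoxy-2-{[4-methoxy-2-(triisopropylsilyloxy)phenyl]methoxy}-3-[(R)-lavandulyl]-4-(triisopropylsilyloxy)phenyl}ethan-1-one | C=C(C)[C@H](CC=C(C)C)Cc1c(O[Si](C(C)C)(C(C)C)C(C)C)cc(OC)c(C(C)=O)c1OCc1ccc(OC)cc1O[Si](C(C)C)(C(C)C)C(C)C | intermediate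
24 | lithium enolate of 23 | C=C(C)[C@H](CC=C(C)C)Cc1c(O[Si](C(C)C)(C(C)C)C(C)C)cc(OC)c(C(=C)O[Li])c1OCc1ccc(OC)cc1O[Si](C(C)C)(C(C)C)C(C)C | intermediate (not isolated)
25 | 4,4,4-trifluoro-1-aryl-butane-1,3-dione from 23 (aryl as in 23) | C=C(C)[C@H](CC=C(C)C)Cc1c(O[Si](C(C)C)(C(C)C)C(C)C)cc(OC)c(C(=O)CC(=O)C(F)(F)F)c1OCc1ccc(OC)cc1O[Si](C(C)C)(C(C)C)C(C)C | intermediate (not isolated)
26 | 2-diazo-1-{6-methoxy-2-{[4-methoxy-2-(triisopropylsilyloxy)phenyl]methoxy}-3-[(R)-lavandulyl]-4-(triisopropylsilyloxy)phenyl}ethan-1-one | C=C(C)[C@H](CC=C(C)C)Cc1c(O[Si](C(C)C)(C(C)C)C(C)C)cc(OC)c(C(=O)C=[N+]=[N-])c1OCc1ccc(OC)cc1O[Si](C(C)C)(C(C)C)C(C)C | intermediate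
27 | (2S)-5-methoxy-2-[4-methoxy-2-(triisopropylsilyloxy)phenyl]-8-[(R)-lavandulyl]-7-(triisopropylsilyloxy)-2,3-dihydro-4H-chromen-4-one | C=C(C)[C@H](CC=C(C)C)Cc1c(O[Si](C(C)C)(C(C)C)C(C)C)cc(OC)c2c1O[C@H](c1ccc(OC)cc1O[Si](C(C)C)(C(C)C)C(C)C)CC2=O | intermediate
28 | (2S)-7-hydroxy-2-(2-hydroxy-4-methoxyphenyl)-5-methoxy-8-[(2R)-5-methyl-2-(prop-1-en-2-yl)hex-4-en-1-yl]-2,3-dihydro-4H-chromen-4-one | C=C(C)[C@H](CC=C(C)C)Cc1c(O)cc(OC)c2c1O[C@H](c1ccc(OC)cc1O)CC2=O | target

**Totals**
Total steps: 16. Longest linear sequence: 12 (steps 1–4, 7–10, 13–16).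

**Steps most likely to fail**

Step 15. The carbene may be captured by the lone pair of O1 to give a five-membered oxonium ylide that collapses by [1,2]-benzyl shift to a benzofuranone skeleton. Discrimination of the two diastereotopic benzylic hydrogens may also be incomplete, so that C2 forms as an epimer mixture. The fallback closes ring C at O1–C2 instead and sets out from 19 and 21. The dianion of 19 (LiN(SiMe3)2, 2.2 equiv, THF, −78 °C) is added to aldehyde 21 to give the β-hydroxy ketone F1 as both carbinol epimers. Intramolecular Mitsunobu etherification (PPh3, DIAD, THF) should give the flavanone as a mixture of 27 and its (2R)-epimer F2. Kinetic resolution by asymmetric transfer hydrogenation of Noyori–Ikariya type (RhCl(C5Me5)[(R,R)-TsDPEN], trivalent rhodium, HCO2H/Et3N, EtOAc, rt) is expected, by the usual aryl ketone model, to reduce the (2R)-epimer to the cis-(2R,4R)-flavan-4-ol F3. The unreduced ketone 27 is then separated by chromatography, and the route is rejoined at 27.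

Step 7. Reductive elimination at the doubly ortho-oxygenated arylpalladium may be slow. β-Hydride elimination and re-insertion could then move the metal along the chain, eroding C2'' and isomerising the diene, or protodezincation could return the reduced arene. The fallback is a copper-catalysed Grignard–tosylate coupling and sets out from 8 and from aryllithium 12 (made from 11 as in step 6). Alcohol 8 is converted with TsCl/pyridine into (S)-lavandulyl tosylate F4. Aryllithium 12 is transmetalated with MgBr2·OEt2 to the arylmagnesium bromide F5. Coupling of F5 with F4 under Li2CuCl4 catalysis (THF, −20 °C → rt) should give 15 directly, where the route is rejoined; steps 4, 6 and 7 are then not needed.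

Step 13. The doubly ortho-substituted, hydrogen-bonded phenol may attack the alkoxyphosphonium intermediate too slowly, so that ionisation of the electron-rich benzylic partner, C-benzylation of ring A or self-condensation take over. The fallback is a Williamson ether synthesis and sets out from 22. The alcohol is converted with CBr4/PPh3 (CH2Cl2, 0 °C) into 4-methoxy-2-(triisopropylsilyloxy)benzyl bromide F6, used crude. The phenoxide of 19 (K2CO3, dry acetone, 50 °C) is alkylated with it to give 23, where the route is rejoined.

**Further compounds**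
F1 | step 15 | 3-hydroxy-1-{2-hydroxy-6-methoxy-3-[(R)-lavandulyl]-4-(triisopropylsilyloxy)phenyl}-3-[4-methoxy-2-(triisopropylsilyloxy)phenyl]propan-1-one (both carbinol epimers) | C=C(C)[C@H](CC=C(C)C)Cc1c(O[Si](C(C)C)(C(C)C)C(C)C)cc(OC)c(C(=O)CC(O)c2ccc(OC)cc2O[Si](C(C)C)(C(C)C)C(C)C)c1O
F2 | step 15 | (2R)-5-methoxy-2-[4-methoxy-2-(triisopropylsilyloxy)phenyl]-8-[(R)-lavandulyl]-7-(triisopropylsilyloxy)-2,3-dihydro-4H-chromen-4-one | C=C(C)[C@H](CC=C(C)C)Cc1c(O[Si](C(C)C)(C(C)C)C(C)C)cc(OC)c2c1O[C@@H](c1ccc(OC)cc1O[Si](C(C)C)(C(C)C)C(C)C)CC2=O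
F3 | step 15 | (2R,4R)-5-methoxy-2-[4-methoxy-2-(triisopropylsilyloxy)phenyl]-8-[(R)-lavandulyl]-7-(triisopropylsilyloxy)chroman-4-ol | C=C(C)[C@H](CC=C(C)C)Cc1c(O[Si](C(C)C)(C(C)C)C(C)C)cc(OC)c2c1O[C@@H](c1ccc(OC)cc1O[Si](C(C)C)(C(C)C)C(C)C)C[C@H]2O
F4 | step 7 | (S)-lavandulyl 4-methylbenzenesulfonate | C=C(C)[C@H](CC=C(C)C)COS(=O)(=O)c1ccc(C)cc1
F5 | step 7 | [4-methoxy-2,6-bis(methoxymethoxy)phenyl]magnesium bromide | COCOc1cc(OC)cc(OCOC)c1[Mg]Br
F6 | step 13 | 4-methoxy-2-(triisopropylsilyloxy)benzyl bromide | COc1ccc(CBr)c(O[Si](C(C)C)(C(C)C)C(C)C)c1
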